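**Retrosynthetic overview**
1. Target 20 ⇐ allylic alcohol (MnO2) ⇐ side-chain ester from the (R)-carbinol and (2R)-2-methylbutanoic acid ⇐ C5 acetyl group (asymmetric transfer hydrogenation), installed by bromination para to O1 and Stille coupling.
2. The cis-(2R,3R) 3-acyloxy unit ⇐ cis-3-ol ⇐ racemic 2-substituted benzofuran-3(2H)-one 10 by dynamic kinetic transfer hydrogenation (C2 is labile through the aromatic enol, so both ring stereocentres are set together).
3. Key disconnection: ring B of 10 is closed onto ring A by forming O1–C7a and C3a–C3 in one aryne annulation between benzyne and the racemic α-hydroxy ester 5 (C3 at the ketone level, the enal carried as a silyl-protected allylic alcohol).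
4. Enabling feature: O1 and C3 sit on the adjacent ring A carbons C7a and C3a and are bridged by the single sp3 carbon C2, so O1–C2–C3 maps onto an α-hydroxy ester (nucleophilic O, electrophilic C) and ring A onto an aryne; the only other ring A substituent (C5) is para to O1, so symmetrical benzyne can be used and C5 functionalised afterwards.
5. Ring order: ring A is bought as the aryne precursor; ring B is the only ring made (step 3).

Key step: step 3

Remark: the (S,S)-catalyst in step 4 is assigned by analogy with 1-indanone (same facial sense, which reads 3R here because C2 outranks C3a); the enantiomeric catalyst would be used if the sense proved opposite.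

Step 1
Reactants: 1 2-bromoprop-2-en-1-ol
Product: 2 [(2-bromoprop-2-en-1-yl)oxy]tri(propan-2-yl)silane
Conditions: TIPSCl, imidazole, CH2Cl2, 0 → 25 °C
Reagents that add atoms: chlorotri(propan-2-yl)silane, CC(C)[Si](Cl)(C(C)C)C(C)C
Why: Imidazole-promoted silylation of a primary allylic alcohol; the triisopropylsilyl ether is chosen because it should survive the fluoride of step 3 and the acid of step 7.

Step 2
Reactants: 2 [(2-bromoprop-2-en-1-yl)oxy]tri(propan-2-yl)silane; 3 ethyl glyoxylate (freshly cracked)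
Product: 5 ethyl 2-hydroxy-3-({[tri(propan-2-yl)silyl]oxy}methyl)but-3-enoate (racemic), via vinylchromium dichloride 4 (not isolated)
Conditions: CrCl2 (4 equiv), NiCl2 (5 mol %), DMF, 25 °C; aq NH4Cl
Reagents that add atoms: none
Why: Nozaki–Hiyama–Kishi reaction, in which zerovalent nickel inserts into the vinyl C–Br bond, transmetalation gives the vinylchromium species 4, and this adds to the aldehyde of 3 without touching the ester; the carbinol centre is made racemic on purpose because it is equilibrated in step 4.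

Step 3
Reactants: 5 ethyl 2-hydroxy-3-({[tri(propan-2-yl)silyl]oxy}methyl)but-3-enoate (racemic, 1.3 equiv); 6 2-(trimethylsilyl)phenyl trifluoromethanesulfonate
Product: 10 2-(3-{[tri(propan-2-yl)silyl]oxy}prop-1-en-2-yl)-1-benzofuran-3(2H)-one (racemic), via benzyne 7 (not isolated), via aryl carbanion 8 (not isolated), via caesium enolate 9 (not isolated)
Conditions: CsF (4 equiv), 18-crown-6 (0.2 equiv), THF, 25 °C, 6 added over 4 h; then AcOH, −20 °C
Reagents that add atoms: none
Why: Proposed new method: fluoride converts 6 into benzyne 7 and, in excess, removes the hydroxyl proton of 5 from solution as CsHF2, so the caesium alkoxide of 5 should add through oxygen to 7 (O1–C7a) and the aryl carbanion 8, with no proton source at hand, should attack the ester carbonyl four atoms away (C3a–C3), expel ethoxide and rest as the aromatic caesium enolate 9 until cold acidic quench protonates C2 to give 10. The closest known reaction type is the aryne annulation by nucleophilic addition followed by intramolecular acyl substitution, established for salicylate esters (xanthones) and for N-sulfonyl α-amino esters and ketones (indolin-3-ones, indoles); an aliphatic α-hydroxy ester has not been used in this way. Ring B is closed by 5-exo-trig attack of the C3a carbanion on the ester C=O, the O1–C7a bond having been formed intermolecularly just before. No stereocentre is fixed here: C3 is a carbonyl carbon, and C2, already present in 5, is deliberately left racemic and labile for step 4. Regioselectivity does not arise because 7 is symmetrical; the selectivity needed is capture of 8 by the ester and not by a proton, and O- instead of C-attack of the alkoxide, which the excess CsF, the aprotic medium, the slow release of 7 and the five-membered transition state should secure, while the slight excess of 5 keeps 9 from being arylated by surplus 7.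

Step 4
Reactants: 10 2-(3-{[tri(propan-2-yl)silyl]oxy}prop-1-en-2-yl)-1-benzofuran-3(2H)-one (racemic)
Product: 11 (2R,3R)-2-(3-{[tri(propan-2-yl)silyl]oxy}prop-1-en-2-yl)-2,3-dihydro-1-benzofuran-3-ol
Conditions: RuCl[(S,S)-TsDPEN](p-cymene) (2 mol %), HCO2H/Et3N (5:2), EtOAc, 25 °C
Reagents that add atoms: none
Why: Noyori–Ikariya asymmetric transfer hydrogenation under dynamic kinetic resolution: C2 of 10 should epimerise fast by enolisation to the aromatic 3-hydroxybenzofuran while the catalyst delivers hydride to one carbonyl face (3R) and only to the ketone enantiomer whose C2 substituent lies on the opposite face, which gives the cis-(2R,3R) alcohol.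

Step 5
Reactants: 11 (2R,3R)-2-(3-{[tri(propan-2-yl)silyl]oxy}prop-1-en-2-yl)-2,3-dihydro-1-benzofuran-3-ol
Product: 12 (2R,3R)-2-(3-{[tri(propan-2-yl)silyl]oxy}prop-1-en-2-yl)-2,3-dihydro-1-benzofuran-3-yl 3-methylbutanoate
Conditions: 3-methylbutanoyl chloride, pyridine, DMAP (cat.), CH2Cl2, 0 °C
Reagents that add atoms: 3-methylbutanoyl chloride, CC(C)CC(=O)Cl
Why: DMAP-catalysed acylation of a secondary benzylic alcohol with an acid chloride; the C–O bond at C3 is not broken, so both stereocentres are retained.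

Step 6
Reactants: 12 (2R,3R)-2-(3-{[tri(propan-2-yl)silyl]oxy}prop-1-en-2-yl)-2,3-dihydro-1-benzofuran-3-yl 3-methylbutanoate
Product: 13 (2R,3R)-5-bromo-2-(3-{[tri(propan-2-yl)silyl]oxy}prop-1-en-2-yl)-2,3-dihydro-1-benzofuran-3-yl 3-methylbutanoate
Conditions: NBS (1.05 equiv), MeCN, 0 → 25 °C, dark
Reagents that add atoms: N-bromosuccinimide, O=C1CCC(=O)N1Br
Why: Electrophilic aromatic bromination, directed by the ring oxygen O1 to its para position C5 as is usual for 2,3-dihydrobenzofurans; in dry acetonitrile in the dark the activated arene should react faster than the electron-poor, doubly allylic-oxygenated 1,1-disubstituted alkene.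

Step 7
Reactants: 13 (2R,3R)-5-bromo-2-(3-{[tri(propan-2-yl)silyl]oxy}prop-1-en-2-yl)-2,3-dihydro-1-benzofuran-3-yl 3-methylbutanoate
Product: 15 (2R,3R)-5-acetyl-2-(3-{[tri(propan-2-yl)silyl]oxy}prop-1-en-2-yl)-2,3-dihydro-1-benzofuran-3-yl 3-methylbutanoate, via enol ether 14 (not isolated)
Conditions: tributyl(1-ethoxyethenyl)stannane, Pd(PPh3)4 (5 mol %), toluene, 90 °C; then 1 M aq HCl, THF, 0 °C, 15 min
Reagents that add atoms: tributyl(1-ethoxyethenyl)stannane, CCCC[Sn](CCCC)(CCCC)C(=C)OCC; water, O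
Why: Stille coupling of the aryl bromide under neutral conditions, then mild acid hydrolysis of enol ether 14 to the methyl ketone; the silyl ether and the ester should tolerate the brief cold acid.

Step 8
Reactants: 15 (2R,3R)-5-acetyl-2-(3-{[tri(propan-2-yl)silyl]oxy}prop-1-en-2-yl)-2,3-dihydro-1-benzofuran-3-yl 3-methylbutanoate
Product: 16 (2R,3R)-5-[(1R)-1-hydroxyethyl]-2-(3-{[tri(propan-2-yl)silyl]oxy}prop-1-en-2-yl)-2,3-dihydro-1-benzofuran-3-yl 3-methylbutanoate
Conditions: RuCl[(R,R)-TsDPEN](p-cymene) (1 mol %), HCO2H/Et3N (5:2), 25 °C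
Reagents that add atoms: none
Why: Noyori–Ikariya asymmetric transfer hydrogenation of an aryl methyl ketone; the (R,R)-catalyst should give the (R)-1-arylethanol, as with acetophenone, and leave the ester, the silyl ether and the isolated alkene untouched.

Step 9
Reactants: 16 (2R,3R)-5-[(1R)-1-hydroxyethyl]-2-(3-{[tri(propan-2-yl)silyl]oxy}prop-1-en-2-yl)-2,3-dihydro-1-benzofuran-3-yl 3-methylbutanoate; 17 (2R)-2-methylbutanoic acid
Product: 18 (2R,3R)-5-{(1R)-1-[(2R)-2-methylbutanoyloxy]ethyl}-2-(3-{[tri(propan-2-yl)silyl]oxy}prop-1-en-2-yl)-2,3-dihydro-1-benzofuran-3-yl 3-methylbutanoate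
Conditions: DCC, DMAP (cat.), CH2Cl2, 0 → 25 °C
Reagents that add atoms: none
Why: Steglich esterification, which breaks neither the carbinol C–O bond nor the acid α-centre, so both configurations are retained.

Step 10
Reactants: 18 (2R,3R)-5-{(1R)-1-[(2R)-2-methylbutanoyloxy]ethyl}-2-(3-{[tri(propan-2-yl)silyl]oxy}prop-1-en-2-yl)-2,3-dihydro-1-benzofuran-3-yl 3-methylbutanoate
Product: 19 (2R,3R)-2-(3-hydroxyprop-1-en-2-yl)-5-{(1R)-1-[(2R)-2-methylbutanoyloxy]ethyl}-2,3-dihydro-1-benzofuran-3-yl 3-methylbutanoate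
Conditions: HF·pyridine, pyridine, THF, 0 → 25 °C
Reagents that add atoms: none
Why: Fluoride cleavage of a primary silyl ether; the pyridine buffer should keep both esters, including the acid-sensitive p-alkoxybenzylic one, intact.

Step 11
Reactants: 19 (2R,3R)-2-(3-hydroxyprop-1-en-2-yl)-5-{(1R)-1-[(2R)-2-methylbutanoyloxy]ethyl}-2,3-dihydro-1-benzofuran-3-yl 3-methylbutanoate
Product: 20 (2R,3R)-5-{(1R)-1-[(2R)-2-methylbutanoyloxy]ethyl}-2-(3-oxoprop-1-en-2-yl)-2,3-dihydro-1-benzofuran-3-yl 3-methylbutanoate (CNP0154159.2)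
Conditions: activated MnO2 (excess), CH2Cl2, 25 °C
Reagents that add atoms: none
Why: MnO2 oxidation of an allylic alcohol to the enal under neutral conditions, so no ester cleavage or epimerisation is expected.

**Compound list**
1 | 2-bromoprop-2-en-1-ol | C=C(Br)CO | starting material
2 | [(2-bromoprop-2-en-1-yl)oxy]tri(propan-2-yl)silane | C=C(Br)CO[Si](C(C)C)(C(C)C)C(C)C | intermediate
3 | ethyl glyoxylate | CCOC(=O)C=O | starting material
4 | dichloro(3-{[tri(propan-2-yl)silyl]oxy}prop-1-en-2-yl)chromium | C=C(CO[Si](C(C)C)(C(C)C)C(C)C)[Cr](Cl)Cl | intermediate (not isolated)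
5 | ethyl 2-hydroxy-3-({[tri(propan-2-yl)silyl]oxy}methyl)but-3-enoate (racemic) | CCOC(=O)C(O)C(=C)CO[Si](C(C)C)(C(C)C)C(C)C | intermediate
6 | 2-(trimethylsilyl)phenyl trifluoromethanesulfonate | C[Si](C)(C)c1ccccc1OS(=O)(=O)C(F)(F)F | starting material
7 | benzyne | C1#CC=CC=C1 | intermediate (not isolated)
8 | caesium 2-{[1-ethoxy-1-oxo-3-({[tri(propan-2-yl)silyl]oxy}methyl)but-3-en-2-yl]oxy}benzen-1-ide | CCOC(=O)C(Oc1cccc[c-]1)C(=C)CO[Si](C(C)C)(C(C)C)C(C)C.[Cs+] | intermediate (not isolated)
9 | caesium 2-(3-{[tri(propan-2-yl)silyl]oxy}prop-1-en-2-yl)-1-benzofuran-3-olate | C=C(CO[Si](C(C)C)(C(C)C)C(C)C)c1oc2ccccc2c1[O-].[Cs+] | intermediate (not isolated)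
10 | 2-(3-{[tri(propan-2-yl)silyl]oxy}prop-1-en-2-yl)-1-benzofuran-3(2H)-one (racemic) | C=C(CO[Si](C(C)C)(C(C)C)C(C)C)C1Oc2ccccc2C1=O | intermediate
11 | (2R,3R)-2-(3-{[tri(propan-2-yl)silyl]oxy}prop-1-en-2-yl)-2,3-dihydro-1-benzofuran-3-ol | C=C(CO[Si](C(C)C)(C(C)C)C(C)C)[C@H]1Oc2ccccc2[C@H]1O | intermediate
12 | (2R,3R)-2-(3-{[tri(propan-2-yl)silyl]oxy}prop-1-en-2-yl)-2,3-dihydro-1-benzofuran-3-yl 3-methylbutanoate | C=C(CO[Si](C(C)C)(C(C)C)C(C)C)[C@H]1Oc2ccccc2[C@H]1OC(=O)CC(C)C | intermediate
13 | (2R,3R)-5-bromo-2-(3-{[tri(propan-2-yl)silyl]oxy}prop-1-en-2-yl)-2,3-dihydro-1-benzofuran-3-yl 3-methylbutanoate | C=C(CO[Si](C(C)C)(C(C)C)C(C)C)[C@H]1Oc2ccc(Br)cc2[C@H]1OC(=O)CC(C)C | intermediate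
14 | (2R,3R)-5-(1-ethoxyethenyl)-2-(3-{[tri(propan-2-yl)silyl]oxy}prop-1-en-2-yl)-2,3-dihydro-1-benzofuran-3-yl 3-methylbutanoate | C=C(CO[Si](C(C)C)(C(C)C)C(C)C)[C@H]1Oc2ccc(C(=C)OCC)cc2[C@H]1OC(=O)CC(C)C | intermediate (not isolated)
15 | (2R,3R)-5-acetyl-2-(3-{[tri(propan-2-yl)silyl]oxy}prop-1-en-2-yl)-2,3-dihydro-1-benzofuran-3-yl 3-methylbutanoate | C=C(CO[Si](C(C)C)(C(C)C)C(C)C)[C@H]1Oc2ccc(C(C)=O)cc2[C@H]1OC(=O)CC(C)C | intermediate
16 | (2R,3R)-5-[(1R)-1-hydroxyethyl]-2-(3-{[tri(propan-2-yl)silyl]oxy}prop-1-en-2-yl)-2,3-dihydro-1-benzofuran-3-yl 3-methylbutanoate | C=C(CO[Si](C(C)C)(C(C)C)C(C)C)[C@H]1Oc2ccc([C@@H](C)O)cc2[C@H]1OC(=O)CC(C)C | intermediate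
17 | (2R)-2-methylbutanoic acid | CC[C@@H](C)C(=O)O | starting material
18 | (2R,3R)-5-{(1R)-1-[(2R)-2-methylbutanoyloxy]ethyl}-2-(3-{[tri(propan-2-yl)silyl]oxy}prop-1-en-2-yl)-2,3-dihydro-1-benzofuran-3-yl 3-methylbutanoate | C=C(CO[Si](C(C)C)(C(C)C)C(C)C)[C@H]1Oc2ccc([C@@H](C)OC(=O)[C@H](C)CC)cc2[C@H]1OC(=O)CC(C)C | intermediate
19 | (2R,3R)-2-(3-hydroxyprop-1-en-2-yl)-5-{(1R)-1-[(2R)-2-methylbutanoyloxy]ethyl}-2,3-dihydro-1-benzofuran-3-yl 3-methylbutanoate | C=C(CO)[C@H]1Oc2ccc([C@@H](C)OC(=O)[C@H](C)CC)cc2[C@H]1OC(=O)CC(C)C | intermediate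
20 | (2R,3R)-5-{(1R)-1-[(2R)-2-methylbutanoyloxy]ethyl}-2-(3-oxoprop-1-en-2-yl)-2,3-dihydro-1-benzofuran-3-yl 3-methylbutanoate | C=C(C=O)[C@H]1Oc2ccc([C@@H](C)OC(=O)[C@H](C)CC)cc2[C@H]1OC(=O)CC(C)C | target

**Step count and risks**
Total steps: 11. Longest linear sequence: 11 (1 → 20).

Steps most likely to fail:

Step 3 (proposed new method). The aryl carbanion may be protonated before it closes ring B (plain O–H insertion), the β,γ-double bond of 5 or of the product may migrate into conjugation under the basic fluoride, or the product enolate may be arylated by surplus benzyne. Fallback with known chemistry, setting out from 5: Mitsunobu etherification with 2-iodophenol (PPh3, DIAD, THF, 0 °C) should give ethyl 2-(2-iodophenoxy)-3-({[tri(propan-2-yl)silyl]oxy}methyl)but-3-enoate F1. Iodine–magnesium exchange with i-PrMgCl·LiCl (THF, −40 °C) and intramolecular acylation of the ester (Parham-type cyclisation) should then close ring B and return to the route at 10.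

Step 4. The exocyclic alkene may slip into conjugation with the ketone through the enol under the amine-buffered conditions, or enolisation may be too slow relative to reduction, eroding the cis selectivity and enantiopurity. Fallback, setting out from 10: reduction with L-Selectride (LiBH(s-Bu)3, THF, −78 °C), with hydride delivered anti to the C2 substituent under non-equilibrating conditions, should give racemic cis-2-(3-{[tri(propan-2-yl)silyl]oxy}prop-1-en-2-yl)-2,3-dihydro-1-benzofuran-3-ol F2. Resolution by preparative chromatography on a chiral stationary phase returns the (2R,3R) enantiomer, compound 11.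

Step 6. Electrophilic bromine may attack the alkene in competition with ring A, or regiocontrol may be lost. Fallback, setting out from 5, in which the bromine is brought in regiodefined with the arene: Mitsunobu etherification with 4-bromo-2-iodophenol should give ethyl 2-(4-bromo-2-iodophenoxy)-3-({[tri(propan-2-yl)silyl]oxy}methyl)but-3-enoate F3. Exchange at the aryl iodide only with i-PrMgCl·LiCl (−40 °C) and Parham-type ring closure should give racemic 5-bromo-2-(3-{[tri(propan-2-yl)silyl]oxy}prop-1-en-2-yl)-1-benzofuran-3(2H)-one F4. Dynamic kinetic transfer hydrogenation under the conditions of step 4 should give (2R,3R)-5-bromo-2-(3-{[tri(propan-2-yl)silyl]oxy}prop-1-en-2-yl)-2,3-dihydro-1-benzofuran-3-ol F5, and acylation under the conditions of step 5 returns to the route at 13.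

**Further compounds**
F1 | step 3 | ethyl 2-(2-iodophenoxy)-3-({[tri(propan-2-yl)silyl]oxy}methyl)but-3-enoate (racemic) | CCOC(=O)C(Oc1ccccc1I)C(=C)CO[Si](C(C)C)(C(C)C)C(C)C
F2 | step 4 | racemic cis-2-(3-{[tri(propan-2-yl)silyl]oxy}prop-1-en-2-yl)-2,3-dihydro-1-benzofuran-3-ol | C=C(CO[Si](C(C)C)(C(C)C)C(C)C)[C@H]1Oc2ccccc2[C@H]1O.C=C(CO[Si](C(C)C)(C(C)C)C(C)C)[C@@H]1Oc2ccccc2[C@@H]1O
F3 | step 6 | ethyl 2-(4-bromo-2-iodophenoxy)-3-({[tri(propan-2-yl)silyl]oxy}methyl)but-3-enoate (racemic) | CCOC(=O)C(Oc1ccc(Br)cc1I)C(=C)CO[Si](C(C)C)(C(C)C)C(C)C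
F4 | step 6 | 5-bromo-2-(3-{[tri(propan-2-yl)silyl]oxy}prop-1-en-2-yl)-1-benzofuran-3(2H)-one (racemic) | C=C(CO[Si](C(C)C)(C(C)C)C(C)C)C1Oc2ccc(Br)cc2C1=O
F5 | step 6 | (2R,3R)-5-bromo-2-(3-{[tri(propan-2-yl)silyl]oxy}prop-1-en-2-yl)-2,3-dihydro-1-benzofuran-3-ol | C=C(CO[Si](C(C)C)(C(C)C)C(C)C)[C@H]1Oc2ccc(Br)cc2[C@H]1O
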